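**Plan**

- Retrosynthesis: the two C7–H bonds are cut first (carbinols back to ketones), then the two aryl O–C8 ether bonds. This frees a meso all-cis bis-phenol core and two copies of one lactate-derived α-mesyloxy ketone. In the core, the C3–H and C4–H bonds are cut next and the O1–C5 bond last.
- Enabling feature: with a C3=C4 double bond, the oxolane ring (O1, C2–C5) is a 2,5-diaryl-3,4-dimethyl-2,5-dihydrofuran. Moving O1 from C5 back to C3 turns it into the isomeric alkenyl oxirane of a symmetric 1,4-diaryl-2,3-dimethylbutadiene. The cis aryls on C2 and C5 leave only one face of the ring alkene open.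
- Forward order: a twofold Heck arylation joins the aryl–C4–aryl chain and mono-epoxidation makes the three-membered ring. Copper catalysis enlarges it to the five-membered ring and hydrogenation saturates it. Ester cleavage, twofold etherification and twofold ketone reduction follow.
- Core configuration: E alkene geometry is copied into the oxirane by syn addition. C5 is set by a suprafacial oxygen shift (2,5-cis). C3 and C4 are set by hydrogenation anti to the aryls (all-cis). The core is meso, so a racemic oxirane is sufficient.
- Absolute configuration: C8 and C8' (S) come from methyl (R)-lactate by SN2 inversion. C7 and C7' (R, erythro) come from chelation-controlled hydride delivery.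

Key step: step 4

Remark on labels: O1 and C2–C5 denote the oxolane ring (aryls on C2 and C5, methyls on C3 and C4), and the same labels are used for the oxirane precursor. C7/C7' are the side-chain carbinol carbons and C8/C8' the ether-bearing carbons.

Remark on the structure: the SMILES reads as an all-cis (2S,3R,4S,5R) core carrying two identical erythro (7R,8S) side chains. Because the core alone is meso, one stereoisomer results whichever phenol is etherified first.

Remark on twofold functional-group steps (6, 10, 11): the half-converted species is treated as a stage of the same reaction and is not listed separately.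

**Step 1**
Reactants: 1 4-bromo-2-methoxyphenol
Product: 2 4-bromo-2-methoxyphenyl pivalate
Conditions: PivCl, Et3N, DMAP (cat.), CH2Cl2, 0 °C → rt
Reagents that add atoms: pivaloyl chloride, CC(C)(C)C(=O)Cl
Why: DMAP-catalysed O-acylation of a phenol; an ester is preferred to an ether because it makes the para oxygen a weak donor, which later keeps the aryl oxirane from ionising at its benzylic carbon, and it is removed by mild base without hydrogenolysis conditions near the benzylic ring C–O bonds.

**Step 2**
Reactants: 2 4-bromo-2-methoxyphenyl pivalate (2.2 equiv), 3 2,3-dimethylbuta-1,3-diene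
Product: 5 (1E,3E)-1,4-bis[3-methoxy-4-(pivaloyloxy)phenyl]-2,3-dimethylbuta-1,3-diene, via mono-arylated diene 4 (not isolated)
Conditions: Pd(OAc)2 (5 mol %), P(o-tol)3 (20 mol %), Et3N, MeCN, 110 °C, sealed vessel
Reagents that add atoms: none
Why: Twofold Heck arylation of a conjugated diene, in which the arylpalladium bromide adds to each unsubstituted CH2 terminus, the resulting π-allyl palladium species loses the benzylic β-hydrogen to restore conjugation, and each aryl ends up trans to the larger alkenyl residue (E), the symmetric (E,E) isomer being purified by crystallisation.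

**Step 3**
Reactants: 5 (1E,3E)-diaryl diene
Product: 6 rac-(2S*,3S*)-2-[3-methoxy-4-(pivaloyloxy)phenyl]-3-methyl-3-{(1E)-1-[3-methoxy-4-(pivaloyloxy)phenyl]prop-1-en-2-yl}oxirane (C2 aryl cis to the C3 methyl and trans to the alkenyl group)
Conditions: mCPBA (0.9 equiv), NaHCO3, CH2Cl2/H2O, 0 °C; recovered 5 recycled
Reagents that add atoms: mCPBA, OOC(=O)c1cccc(Cl)c1
Why: Prilezhaev epoxidation is a concerted syn addition, so the E geometry fixes the relative configuration of C2 and C3 (racemic, since the alkene faces are enantiotopic), while the deficit of peracid, the bicarbonate buffer and the deactivation of the remaining alkene by the first oxirane should hold the reaction at the mono-epoxide.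

**Step 4**
Reactants: 6 rac-alkenyl oxirane
Product: 7 cis-2,5-bis[3-methoxy-4-(pivaloyloxy)phenyl]-3,4-dimethyl-2,5-dihydrofuran (meso)
Conditions: Cu(hfacac)2 (5 mol %), toluene, 120 °C, sealed tube
Reagents that add atoms: none
Why: The Lewis-acidic divalent copper centre of Cu(hfacac)2 binds the oxirane oxygen and breaks the O1–C3 bond, the weaker of the two because C3 is tertiary and allylic, to give a copper alkoxide held through C2 next to a C3–C4–C5 allyl cation (or its σ-allyl copper equivalent); the oxygen then bonds to C5, so that O1 has moved from C3 to C5 and the alkene from C4=C5 to C3=C4. The closest known reaction type is the Cu(hfacac)2-catalysed ring expansion of vinyl oxiranes to 2,5-dihydrofurans, which is established for alkyl-, aryl- and trisubstituted members of this substrate class. The one ring that closes is the five-membered O1–C2–C3–C4–C5 ring, in a formal 5-endo-trig attack of the alkoxide on the allyl terminus, feasible because the acceptor is cationic, C2 sits on the inner position of C3 (s-cis form, with only the small C5–H pointing inward) and copper can hand the oxygen over through a six-membered oxacupracycle followed by reductive elimination. C2 keeps its configuration since the O1–C2 bond is never broken, and the one new stereocentre C5 is controlled by suprafacial transfer: oxygen leaves and returns on the same face of the allyl plane, and with the C2 aryl trans to the alkenyl group on the oxirane and the C5 aryl on the outer (E) position this geometry puts both aryls on one ring face, so that both enantiomers of 6 converge on the meso cis isomer 7. The step needs O1–C3 over O1–C2 cleavage, 1,3- over 1,2-migration and retention of the stereochemical information; the pivalate esters make both aryl groups weak cation donors, which disfavours benzylic O1–C2 opening and Meinwald-type shifts and keeps the open species too short-lived for rotation about C4–C5.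

**Step 5**
Reactants: 7 cis-dihydrofuran
Product: 8 (2S,3R,4S,5R)-2,5-bis[3-methoxy-4-(pivaloyloxy)phenyl]-3,4-dimethyloxolane (all-cis, meso)
Conditions: H2 (5 bar), 5% Rh/Al2O3, EtOAc, rt
Reagents that add atoms: none
Why: Heterogeneous syn hydrogenation, in which the two cis aryls block one face of the flat ring so that both hydrogens reach C3 and C4 from the open face and push the methyls onto the aryl face (all-cis), rhodium on alumina being chosen because it saturates hindered ring alkenes, as in the known cis hydrogenation of 2,5-diaryl-3,4-dimethylfurans, with little hydrogenolysis of allylic or benzylic C–O bonds.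

**Step 6**
Reactants: 8 all-cis oxolane dipivalate
Product: 9 4,4'-[(2S,3R,4S,5R)-3,4-dimethyloxolane-2,5-diyl]bis(2-methoxyphenol) (all-cis, meso)
Conditions: K2CO3, MeOH/THF, rt; aq NH4Cl
Reagents that add atoms: none
Why: Base-mediated methanolysis (transesterification) of two aryl esters with phenoxide as a good leaving group, under conditions that touch none of the four ring stereocentres.

**Step 7**
Reactants: 10 methyl (R)-lactate
Product: 11 (R)-2-hydroxy-N-methoxy-N-methylpropanamide
Conditions: MeNH(OMe)·HCl, iPrMgCl, THF, −20 → 0 °C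
Reagents that add atoms: N,O-dimethylhydroxylamine hydrochloride, CNOC.Cl
Why: Weinreb amide formation from an ester with the chloromagnesium amide made in the flask, a reaction routinely run on unprotected lactates, in which the magnesium alkoxide of the free hydroxyl shields the stereocentre from enolisation.

**Step 8**
Reactants: 12 4-bromo-1,2-dimethoxybenzene (2.5 equiv), 11 (R)-Weinreb amide
Product: 14 (R)-1-(3,4-dimethoxyphenyl)-2-hydroxypropan-1-one, via 3,4-dimethoxyphenylmagnesium bromide 13 (not isolated)
Conditions: Mg, THF, reflux; then 11, THF, 0 °C → rt; aq NH4Cl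
Reagents that add atoms: magnesium, [Mg] (retained only in 13)
Why: Grignard addition to a Weinreb amide, in which the first equivalent of 13 deprotonates the hydroxyl and the second forms a chelated tetrahedral intermediate that lasts until the quench, so that neither over-addition nor epimerisation of the α-carbon should occur.

**Step 9**
Reactants: 14 (R)-α-hydroxy ketone
Product: 15 (R)-1-(3,4-dimethoxyphenyl)-1-oxopropan-2-yl methanesulfonate
Conditions: MsCl, Et3N, CH2Cl2, −10 °C
Reagents that add atoms: methanesulfonyl chloride, CS(=O)(=O)Cl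
Why: O-sulfonylation of a secondary alcohol leaves the C8–O bond and hence the R configuration untouched, and the short reaction time at low temperature avoids enolisation while installing a leaving group activated by the adjacent carbonyl.

**Step 10**
Reactants: 9 all-cis bis-phenol, 15 (R)-mesylate (2.2 equiv)
Product: 16 (2S,2'S)-2,2'-{[(2S,3R,4S,5R)-3,4-dimethyloxolane-2,5-diyl]bis[(2-methoxy-4,1-phenylene)oxy]}bis[1-(3,4-dimethoxyphenyl)propan-1-one]
Conditions: BEMP (2-tert-butylimino-2-diethylamino-1,3-dimethylperhydro-1,3,2-diazaphosphorine, 2.4 equiv), MeCN, 0 °C → rt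
Reagents that add atoms: none
Why: Twofold Williamson-type SN2 O-alkylation of the phenoxides on the carbonyl-activated secondary mesylate proceeds with inversion (R to S at C8 and C8'), and the hindered metal-free phosphazene base generates the phenoxide without enolising either ketone.

**Step 11**
Reactants: 16 bis-ketone
Product: 17 (1R,2S)-1-(3,4-dimethoxyphenyl)-2-[4-[(2S,3R,4S,5R)-5-[4-[(1R,2S)-1-(3,4-dimethoxyphenyl)-1-hydroxypropan-2-yl]oxy-3-methoxyphenyl]-3,4-dimethyloxolan-2-yl]-2-methoxyphenoxy]propan-1-ol (target)
Conditions: Zn(BH4)2 (ethereal solution prepared beforehand), Et2O/CH2Cl2, −40 → 0 °C; H2O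
Reagents that add atoms: none
Why: Cram-chelate (chelation-controlled) hydride reduction, in which the zinc dication ties the carbonyl oxygen to the C8 aryloxy oxygen (assisted by the neighbouring ring methoxy group) and hydride enters past the small C8–H to give the anti (erythro) 7R,8S and 7'R,8'S carbinols, whereas a non-chelated Felkin–Anh reduction would lead to the unwanted threo 7S,8S series.

**Compound list**

1 | 4-bromo-2-methoxyphenol | COc1cc(Br)ccc1O | starting material
2 | 4-bromo-2-methoxyphenyl pivalate | COc1cc(Br)ccc1OC(=O)C(C)(C)C | intermediate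
3 | 2,3-dimethylbuta-1,3-diene | CC(=C)C(C)=C | starting material
4 | 4-[(1E)-2,3-dimethylbuta-1,3-dien-1-yl]-2-methoxyphenyl pivalate (mono-arylated diene, not isolated) | COc1cc(/C=C(C)/C(C)=C)ccc1OC(=O)C(C)(C)C | intermediate
5 | (1E,3E)-1,4-bis[3-methoxy-4-(pivaloyloxy)phenyl]-2,3-dimethylbuta-1,3-diene | COc1cc(/C=C(C)/C(C)=C/c2ccc(OC(=O)C(C)(C)C)c(OC)c2)ccc1OC(=O)C(C)(C)C | intermediate
6 | rac-(2S*,3S*)-2-aryl-3-methyl-3-[(1E)-1-arylprop-1-en-2-yl]oxirane, aryl = 3-methoxy-4-(pivaloyloxy)phenyl (one enantiomer drawn) | COc1cc(ccc1OC(=O)C(C)(C)C)[C@@H]1O[C@@]1(C)/C(C)=C/c1ccc(OC(=O)C(C)(C)C)c(OC)c1 | intermediate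
7 | cis-2,5-bis[3-methoxy-4-(pivaloyloxy)phenyl]-3,4-dimethyl-2,5-dihydrofuran (meso) | COc1cc(ccc1OC(=O)C(C)(C)C)[C@H]1O[C@@H](c2ccc(OC(=O)C(C)(C)C)c(OC)c2)C(C)=C1C | intermediate
8 | (2S,3R,4S,5R)-2,5-bis[3-methoxy-4-(pivaloyloxy)phenyl]-3,4-dimethyloxolane (all-cis, meso) | COc1cc(ccc1OC(=O)C(C)(C)C)[C@H]1O[C@@H](c2ccc(OC(=O)C(C)(C)C)c(OC)c2)[C@@H](C)[C@H]1C | intermediate
9 | 4,4'-[(2S,3R,4S,5R)-3,4-dimethyloxolane-2,5-diyl]bis(2-methoxyphenol) (all-cis, meso) | COc1cc(ccc1O)[C@H]1O[C@@H](c2ccc(O)c(OC)c2)[C@@H](C)[C@H]1C | intermediate
10 | methyl (R)-lactate | C[C@@H](O)C(=O)OC | starting material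
11 | (R)-2-hydroxy-N-methoxy-N-methylpropanamide | C[C@@H](O)C(=O)N(C)OC | intermediate
12 | 4-bromo-1,2-dimethoxybenzene | COc1ccc(Br)cc1OC | starting material
13 | 3,4-dimethoxyphenylmagnesium bromide (not isolated) | COc1ccc([Mg]Br)cc1OC | intermediate
14 | (R)-1-(3,4-dimethoxyphenyl)-2-hydroxypropan-1-one | C[C@@H](O)C(=O)c1ccc(OC)c(OC)c1 | intermediate
15 | (R)-1-(3,4-dimethoxyphenyl)-1-oxopropan-2-yl methanesulfonate | C[C@@H](OS(C)(=O)=O)C(=O)c1ccc(OC)c(OC)c1 | intermediate
16 | bis[(S)-α-aryloxy ketone] on the all-cis core | COc1ccc(C(=O)[C@H](C)Oc2ccc([C@H]3O[C@@H](c4ccc(O[C@@H](C)C(=O)c5ccc(OC)c(OC)c5)c(OC)c4)[C@@H](C)[C@H]3C)cc2OC)cc1OC | intermediate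
17 | CNP0116650.5, all-cis core with two (7R,8S) side chains | COc1ccc([C@@H](O)[C@H](C)Oc2ccc([C@H]3O[C@@H](c4ccc(O[C@@H](C)[C@H](O)c5ccc(OC)c(OC)c5)c(OC)c4)[C@@H](C)[C@H]3C)cc2OC)cc1OC | target

**Step count**

Total step count: 11.
Longest linear sequence: 8 (steps 1–6, 10, 11). The side-chain ketone takes 3 steps (7–9).

**Steps most likely to fail**

1. Step 4.
   - Risk: ionisation may outrun ring closure, leading to 1,2-hydride or alkenyl shifts to carbonyl compounds or to proton loss from a methyl group. Rotation about C4–C5 in the open species may also erode the cis sense.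
   - Fallback, from 5 to 8: dye-sensitised photooxygenation of 5 (O2, tetraphenylporphyrin, visible light, CH2Cl2, 0 °C) should add singlet oxygen suprafacially across the s-cis diene. This gives the cis-3,6-diaryl-4,5-dimethyl-3,6-dihydro-1,2-dioxine F1.
   - Et3N then triggers a Kornblum–DeLaMare rearrangement to the (Z)-γ-hydroxy enone F2. A trace of TsOH cyclises it, with loss of water, to the 2,5-diaryl-3,4-dimethylfuran F3.
   - Hydrogenation of F3 over Rh/Al2O3 delivers all four hydrogens from one face and gives 8.
   - Dihydrofuran material of eroded cis purity from step 4 can be brought into the same furan F3 with DDQ.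

2. Step 2.
   - Risk: β-hydride elimination from the π-allyl palladium intermediate may be slow, or may go toward a methyl group and give non-conjugated isomers. The second arylation may stay incomplete, and the volatile diene may be lost or oligomerise.
   - Fallback, from 2 to 5: Sonogashira coupling of 2 with propyne (PdCl2(PPh3)2, CuI, Et3N, THF, 60 °C) gives the 1-arylpropyne F4.
   - Copper-catalysed syn borylcupration and protonation (B2pin2, CuCl, Xantphos, NaOtBu cat., MeOH, THF, rt) places boron on the methyl-bearing carbon and gives the (Z)-alkenyl pinacol boronate F5.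
   - Oxidative homocoupling (Pd(OAc)2 cat., O2, mild base) joins two alkenyl units with retention, so the (E,E) geometry of 5 is defined by construction.

3. Step 11.
   - Risk: an aryl ether oxygen binds zinc only weakly. Open-chain Felkin–Anh delivery may therefore compete, giving poor facial selectivity at one or both carbonyl groups.
   - Fallback, from 9, 10 and 13 to 17: the carbinol centres are made by C–C bond formation, for which the Felkin–Anh mode gives the erythro series.
   - Mitsunobu etherification of 9 with 10 (PPh3, DIAD, THF) inverts the lactate carbon and gives the bis[(S)-2-aryloxypropanoate] F6.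
   - iBu2AlH (CH2Cl2, −78 °C) stops at the bis[(S)-2-aryloxypropanal] F7.
   - Grignard reagent 13 is transmetalated with ClTi(OiPr)3 to the non-chelating 3,4-dimethoxyphenyltitanium triisopropoxide F8. This adds at −78 → −20 °C anti to the aryloxy group and gives the 7R,8S carbinols of 17.

**Further compounds**

F1 | step 4 | cis-3,6-bis[3-methoxy-4-(pivaloyloxy)phenyl]-4,5-dimethyl-3,6-dihydro-1,2-dioxine (meso) | COc1cc(ccc1OC(=O)C(C)(C)C)[C@H]1OO[C@@H](c2ccc(OC(=O)C(C)(C)C)c(OC)c2)C(C)=C1C
F2 | step 4 | rac-(Z)-4-hydroxy-1,4-bis[3-methoxy-4-(pivaloyloxy)phenyl]-2,3-dimethylbut-2-en-1-one | COc1cc(ccc1OC(=O)C(C)(C)C)C(O)/C(C)=C(C)\C(=O)c1ccc(OC(=O)C(C)(C)C)c(OC)c1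
F3 | step 4 | 2,5-bis[3-methoxy-4-(pivaloyloxy)phenyl]-3,4-dimethylfuran | COc1cc(ccc1OC(=O)C(C)(C)C)-c1oc(-c2ccc(OC(=O)C(C)(C)C)c(OC)c2)c(C)c1C
F4 | step 2 | 2-methoxy-4-(prop-1-yn-1-yl)phenyl pivalate | CC#Cc1ccc(OC(=O)C(C)(C)C)c(OC)c1
F5 | step 2 | 2-methoxy-4-[(1Z)-2-(4,4,5,5-tetramethyl-1,3,2-dioxaborolan-2-yl)prop-1-en-1-yl]phenyl pivalate (aryl trans to boron) | COc1cc(/C=C(C)/B2OC(C)(C)C(C)(C)O2)ccc1OC(=O)C(C)(C)C
F6 | step 11 | dimethyl (2S,2'S)-2,2'-{[(2S,3R,4S,5R)-3,4-dimethyloxolane-2,5-diyl]bis[(2-methoxy-4,1-phenylene)oxy]}dipropanoate | COC(=O)[C@H](C)Oc1ccc([C@H]2O[C@@H](c3ccc(O[C@@H](C)C(=O)OC)c(OC)c3)[C@@H](C)[C@H]2C)cc1OC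
F7 | step 11 | (2S,2'S)-2,2'-{[(2S,3R,4S,5R)-3,4-dimethyloxolane-2,5-diyl]bis[(2-methoxy-4,1-phenylene)oxy]}dipropanal | O=C[C@H](C)Oc1ccc([C@H]2O[C@@H](c3ccc(O[C@@H](C)C=O)c(OC)c3)[C@@H](C)[C@H]2C)cc1OC
F8 | step 11 | 3,4-dimethoxyphenyltitanium triisopropoxide | COc1ccc([Ti](OC(C)C)(OC(C)C)OC(C)C)cc1OC
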